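## Retrosynthetic overview
1. The target is the C7-acetate of hydroxy-lactone **23**. **23** comes from a transannular 7-exo epoxide opening of macrocyclic epoxy-tBu-ester **22**. The C20 acid attacks tertiary C8 with inversion, which builds the hindered tertiary lactone C–O bond and sets C8 without any tertiary-alcohol acylation.
2. Macrocycle **22** comes from ring-closing metathesis (acrylate C12=CH2 with terminal C11=CH2), which gives the ring-E enoate (C20 ester cis to C10) that the lactonisation needs.
3. Triene **21** comes from a Horner–Wadsworth–Emmons coupling of phosphonate **12** (C4–C11, from Sharpless AE) with enal **20** (C1–C3, C12–C14; iPr added by syn-carbocupration of an ynoate).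
4. Ring order: the 14-membered carbocycle (RCM) first, then the 7-membered lactone (transannular).

Assumptions:
- D-(−)-DET gives the (7R,8R)-epoxide by analogy with (E)-2-alken-1-ols giving (2R,3R) epoxy alcohols.
- The RCM gives mainly the ring-E isomer.
- 3-(TBSO)propanal is commercial (otherwise two steps from 1,3-propanediol).

## Route

**Step 1**
Reactants: 1 (3-(TBSO)propanal); 2 (2-(triphenylphosphoranylidene)propanal)
Product: 3 ((2E)-5-(TBSO)-2-methylpent-2-enal)
Conditions: toluene, 80 °C
Reagents that add atoms: none
Why: Wittig olefination with a stabilised ylide gives the E-α-methyl enal (>95:5), which fixes the E geometry of the future epoxide.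

**Step 2**
Reactants: 3
Product: 4 ((2E)-5-(TBSO)-2-methylpent-2-en-1-ol)
Conditions: NaBH4, CeCl3·7H2O, MeOH, 0 °C
Reagents that add atoms: none
Why: Luche 1,2-reduction of the enal; no stereocentre is formed.

**Step 3**
Reactants: 4
Product: 5 ({(2R,3R)-3-[2-(TBSO)ethyl]-2-methyloxiran-2-yl}methanol; C8 = R, C7 = R)
Conditions: Ti(OiPr)4, D-(−)-DET, TBHP, 4 Å MS, CH2Cl2, −20 °C
Reagents that add atoms: tert-butyl hydroperoxide, CC(C)(C)OO (supplies the epoxide O)
Why: Sharpless asymmetric epoxidation of the E-allylic alcohol sets C7 and C8 together as the trans-epoxide (7R,8R).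

**Step 4**
Reactants: 5
Product: 6 (the corresponding mesylate)
Conditions: MsCl, Et3N, CH2Cl2, −10 °C, used crude
Reagents that add atoms: methanesulfonyl chloride, CS(=O)(=O)Cl
Why: the primary alcohol is converted to a leaving group; no stereocentre is touched.

**Step 5**
Reactants: 6; 7 (allylmagnesium bromide)
Product: 8 (TBS ether of the but-3-enyl epoxide; C7 = R, C8 = R)
Conditions: 7, CuI (10 mol %), THF, −40 °C
Reagents that add atoms: allylmagnesium bromide, C=CC[Mg]Br (supplies C10, C11 and the terminal CH2)
Why: Cu-catalysed SN2 displacement of the CH2OMs group by the allyl Grignard builds the C9–C10–C11=CH2 RCM partner, and both epoxide stereocentres are untouched.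

**Step 6**
Reactants: 8
Product: 9 (2-[(2R,3R)-3-(but-3-enyl)-3-methyloxiran-2-yl]ethanol)
Conditions: TBAF, THF, 0 °C
Reagents that add atoms: none
Why: fluoride desilylation; the epoxide is stable to these mildly basic conditions.

**Step 7**
Reactants: 9
Product: 10 (the primary iodide)
Conditions: PPh3, I2, imidazole, CH2Cl2, 0 °C
Reagents that add atoms: iodine, II
Why: Garegg–Samuelsson/Appel iodination, buffered by imidazole so the epoxide survives.

**Step 8**
Reactants: 10; 11 (trimethyl phosphonoacetate)
Product: 12 (methyl 4-[(2R,3R)-3-(but-3-enyl)-3-methyloxiranyl]-2-(dimethoxyphosphoryl)butanoate, C4 epimeric)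
Conditions: 11 (3 equiv), NaH, DMF, 0 → 23 °C
Reagents that add atoms: trimethyl phosphonoacetate, COC(=O)CP(=O)(OC)OC (supplies C4 and C18)
Why: SN2 alkylation of the phosphonoacetate anion forms the C4–C5 bond; the C4 epimer mixture is irrelevant because C4 becomes sp2 in step 14.

**Step 9**
Reactants: 13 (tert-butyl 2-(bromomethyl)acrylate); 14 (propargylmagnesium bromide)
Product: 15 (tert-butyl 2-methylidenehex-5-ynoate)
Conditions: 14, CuI (10 mol %), THF, −40 °C
Reagents that add atoms: propargylmagnesium bromide, C#CC[Mg]Br (supplies C1, C2, C14)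
Why: Cu-catalysed allyl–propargyl coupling (SN2 at the allylic bromide) builds the acrylate–alkyne chain in one step.

**Step 10**
Reactants: 15
Product: 16 (7-tert-butyl 1-methyl 6-methylidenehept-2-ynedioate)
Conditions: LiHMDS, THF, −78 °C; then ClCO2Me
Reagents that add atoms: methyl chloroformate, COC(=O)Cl (supplies C3 and its OMe)
Why: deprotonation of the terminal alkyne with a non-nucleophilic base followed by C-acylation gives the ynoate without attacking the acrylate.

**Step 11**
Reactants: 16; 17 (isopropylmagnesium chloride)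
Product: 18 (7-tert-butyl 1-methyl (2E)-6-methylidene-3-isopropylhept-2-enedioate)
Conditions: 17, CuBr·SMe2 (10 mol %), THF, −78 → −40 °C
Reagents that add atoms: isopropylmagnesium chloride, CC(C)[Mg]Cl (supplies C15–C17)
Why: syn-carbocupration of the ynoate places iPr and H cis, so iPr is trans to the ester, which is the C1=C2 geometry of the target; the ynoate is far more electrophilic than the hindered acrylate.

**Step 12**
Reactants: 18
Product: 19 (tert-butyl (5E)-7-hydroxy-2-methylidene-5-isopropylhept-5-enoate)
Conditions: DIBAL-H (2.2 equiv), CH2Cl2, −78 °C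
Reagents that add atoms: none
Why: DIBAL reduces the unhindered methyl enoate while the hindered tBu acrylate survives at −78 °C; the alkene geometry is retained.

**Step 13**
Reactants: 19
Product: 20 (tert-butyl (5E)-2-methylidene-7-oxo-5-isopropylhept-5-enoate)
Conditions: MnO2, CH2Cl2, 23 °C
Reagents that add atoms: none
Why: MnO2 chemoselectively oxidises the allylic alcohol to the enal (C3 aldehyde).

**Step 14**
Reactants: 12; 20
Product: 21 (acyclic triene: methyl (2E)-2-[epoxyalkyl]-5-isopropyl-dienoate bearing the acrylate; (7R,8R)-epoxide; ester trans to C2, iPr trans to C3)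
Conditions: LiCl, DBU, MeCN, 23 °C
Reagents that add atoms: none
Why: Masamune–Roush HWE of an α-alkyl phosphonoacetate with an enal gives the E-2-alkyl-2,4-dienoate, which is the required C3=C4 geometry (ester trans to C2).

**Step 15**
Reactants: 21
Product: 22 (14-membered macrocyclic epoxy tBu ester; (7R,8R); C11=C12 ring-E; C20 ester cis to C10)
Conditions: Hoveyda–Grubbs II (10 mol %), toluene, 1 mM, 80 °C
Reagents that add atoms: none
Why: ring-closing metathesis of the acrylate with the terminal alkene releases ethylene and forms the trisubstituted enoate; in a 14-membered ring the ring-E isomer is favoured, which places the ester on the side of C10 for lactonisation.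

**Step 16**
Reactants: 22
Product: 23 (hydroxy-lactone; 7R,8S)
Conditions: TFA, CH2Cl2, 0 → 23 °C; then aq. NaHCO3 work-up (MeOH, cat. K2CO3 if a C7 trifluoroacetate forms)
Reagents that add atoms: none
Why: TFA cleaves the tBu ester (isobutylene is lost) and activates the tertiary epoxide, and the liberated C20 carboxyl attacks C8 in a 7-exo-tet opening with inversion, giving (7R,8R)-epoxide → (7R,8S) lactone while the C7–O bond is retained. Proposed new method: transannular Markovnikov epoxy-acid cyclisation in a 14-membered cembranoid ring; the ring-E, Z-acid geometry puts C20 on the inside face to attack C8 anti to the epoxide oxygen; the closest known reaction is acid-promoted 7-exo epoxy-acid lactonisation of tertiary epoxides with inversion.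

**Step 17**
Reactants: 23
Product: 24 (Sarcrassin D)
Conditions: Ac2O, pyridine, DMAP (cat.), CH2Cl2, 23 °C
Reagents that add atoms: acetic anhydride, CC(=O)OC(C)=O
Why: acylation of the secondary C7 alcohol proceeds with retention, so no stereocentre changes.

## Compound list
1 | 3-(TBSO)propanal | O=CCCO[Si](C)(C)C(C)(C)C | starting material
2 | 2-(triphenylphosphoranylidene)propanal | CC(C=O)=P(c1ccccc1)(c1ccccc1)c1ccccc1 | starting material
3 | (2E)-5-(TBSO)-2-methylpent-2-enal | O=C/C(C)=C/CCO[Si](C)(C)C(C)(C)C | intermediate
4 | (2E)-5-(TBSO)-2-methylpent-2-en-1-ol | OC/C(C)=C/CCO[Si](C)(C)C(C)(C)C | intermediate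
5 | {(2R,3R)-3-[2-(TBSO)ethyl]-2-methyloxiran-2-yl}methanol | OC[C@@]1(C)O[C@@H]1CCO[Si](C)(C)C(C)(C)C | intermediate
6 | mesylate of 5 | CS(=O)(=O)OC[C@@]1(C)O[C@@H]1CCO[Si](C)(C)C(C)(C)C | intermediate
7 | allylmagnesium bromide | C=CC[Mg]Br | starting material
8 | tert-butyl{2-[(2R,3R)-3-(but-3-enyl)-3-methyloxiran-2-yl]ethoxy}dimethylsilane | C=CCC[C@@]1(C)O[C@@H]1CCO[Si](C)(C)C(C)(C)C | intermediate
9 | 2-[(2R,3R)-3-(but-3-enyl)-3-methyloxiran-2-yl]ethanol | C=CCC[C@@]1(C)O[C@@H]1CCO | intermediate
10 | (2R,3R)-2-(but-3-enyl)-3-(2-iodoethyl)-2-methyloxirane | C=CCC[C@@]1(C)O[C@@H]1CCI | intermediate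
11 | trimethyl phosphonoacetate | COC(=O)CP(=O)(OC)OC | starting material
12 | phosphonoacetate S-fragment | COC(=O)C(CC[C@H]1O[C@]1(C)CCC=C)P(=O)(OC)OC | intermediate
13 | tert-butyl 2-(bromomethyl)acrylate | C=C(CBr)C(=O)OC(C)(C)C | starting material
14 | propargylmagnesium bromide | C#CC[Mg]Br | starting material
15 | tert-butyl 2-methylidenehex-5-ynoate | C#CCCC(=C)C(=O)OC(C)(C)C | intermediate
16 | 7-tert-butyl 1-methyl 6-methylidenehept-2-ynedioate | COC(=O)C#CCCC(=C)C(=O)OC(C)(C)C | intermediate
17 | isopropylmagnesium chloride | CC(C)[Mg]Cl | starting material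
18 | 7-tert-butyl 1-methyl (2E)-6-methylidene-3-isopropylhept-2-enedioate | COC(=O)/C=C(/C(C)C)CCC(=C)C(=O)OC(C)(C)C | intermediate
19 | tert-butyl (5E)-7-hydroxy-2-methylidene-5-isopropylhept-5-enoate | OC/C=C(/C(C)C)CCC(=C)C(=O)OC(C)(C)C | intermediate
20 | tert-butyl (5E)-2-methylidene-7-oxo-5-isopropylhept-5-enoate | O=C/C=C(/C(C)C)CCC(=C)C(=O)OC(C)(C)C | intermediate
21 | acyclic triene epoxide | COC(=O)/C(CC[C@H]1O[C@]1(C)CCC=C)=C/C=C(/C(C)C)CCC(=C)C(=O)OC(C)(C)C | intermediate
22 | macrocyclic epoxy tBu ester | COC(=O)/C1=C/C=C(/C(C)C)CC/C(C(=O)OC(C)(C)C)=C/CC[C@@]2(C)O[C@@H]2CC1 | intermediate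
23 | hydroxy-lactone (7R,8S) | COC(=O)/C1=C/C=C(/C(C)C)CCC2=CCC[C@](C)(OC2=O)[C@H](O)CC1 | intermediate
24 | Sarcrassin D | COC(=O)/C1=C/C=C(/C(C)C)CCC2=CCC[C@](C)(OC2=O)[C@H](OC(C)=O)CC1 | target

## Totals
Total steps: 17. Longest linear sequence: 12 (1 → 3 → 4 → 5 → 6 → 8 → 9 → 10 → 12 → 21 → 22 → 23 → 24, i.e. steps 1–8 and 14–17).

## Three steps most likely to fail
1. **Step 16 (transannular epoxy-acid lactonisation).** Trifluoroacetate may open the epoxide intermolecularly, or the diene may isomerise in acid.
   Fallback: open the epoxide to the anti-diol with aqueous acid, selectively acetylate C7–OH, and close the tertiary lactone with an MNBA/DMAP (Shiina-type) esterification of the Z-acid.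
2. **Step 15 (macro-RCM).** The acrylate/terminal-alkene closure may be slow, or give the ring-Z isomer.
   Fallback: re-route so C11=C12 is formed by a Z-selective intramolecular Ando/Still–Gennari HWE. This needs a C11 aldehyde (from ozonolysis of the terminal alkene) and a diarylphosphonoacetate at C12.
3. **Step 5 (allyl-Grignard SN2 on the neopentyl-like epoxy mesylate).** The Grignard may open the epoxide instead.
   Fallback: make the same epoxide from hex-5-en-1-yne by Zr-catalysed carboalumination/iodination, B-alkyl Suzuki coupling with the borane from benzyl vinyl ether, and Shi epoxidation (D-ketone) of the trisubstituted alkene, which is selective over the terminal alkene.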